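One turn of the catalyst takes one substrate and one reagent and gives one product, so the part of the substrate that can become product has a ceiling: reagent charge over substrate charge, 50.0% for Friday's and 75.9% for Sunday's. Reagent is the limiting reagent in both flasks.

    reagent + catalyst intermediate A → catalyst intermediate B (k1 = 14000 M⁻¹ min⁻¹)
    2 catalyst intermediate A → spent catalyst (k2 = 2500 M⁻¹ min⁻¹)
    substrate + free catalyst ⇌ catalyst intermediate A (K3 = 770 M⁻¹, k3 = 2400 M⁻¹ min⁻¹)
    catalyst intermediate C → free catalyst + product (k4 = 200 min⁻¹)
    reagent + by-product ⇌ idle adduct, settled at all times (K5 = 28 M⁻¹)
    catalyst intermediate B → by-product + catalyst intermediate C (k6 = 1400 min⁻¹)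

all flasks: substrate 0.058 M; free catalyst 44 µM; time 20 min

|  | reagent |
|---|---|
| Friday's | 0.0290 M |
| Sunday's | 0.0440 M |

* part of the substrate that has reacted at the end, Friday's
* part of the substrate that has reacted at the end, Sunday's
* what raising the concentration of reagent from its lowest to its highest value here does to the part of the substrate that has reacted (changes below 5 percentage points count as none) (no change / it rises / it falls)

- percent here means substrate units held: one spent catalyst counts as two
- what is said of by-product includes idle adduct
- for a step with 2 of a species take k times the square, and two of it per event
- run time (Friday's): 20 min

That is the late end; the early end is the opening pace. Free catalyst waits for substrate, intermediate A for reagent, and intermediates B and C for their own steps. With the charges held, the first two waits are pseudo-first-order. Intermediate A goes back more slowly than it goes on, so I drop the way back, and one turn on Friday's takes 0.922 s.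

I call the reagent clock 10.1 min on Friday's: reagent charge over catalyst charge, times the time of one turn, which is the time the opening pace needs to reach the ceiling. Sunday's turn of 0.871 s gives a clock of 14.5 min.

To join the ends I take the ceiling times one minus e to the power of minus time over clock, which starts at the opening pace and flattens at the ceiling. I count neither catalyst loss nor adduct. Friday's comes to 43.1% and Sunday's to 56.7%, so I expect a rise of 14 percentage points.

The forecast says 47% and 63%, and it rises, starting from “Each turnover uses one reagent”.

The simulation gives 46.8% for Friday's and 62.7% for Sunday's, and it rises by 16 points. My curve stands 3.7 points low on Friday's and 6.0 points low on Sunday's.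

After 200 min, Friday's stands at 50.1% and Sunday's at 75.9%, beside their ceilings. The neighbour of Friday's charged with 0.049 M of reagent has a ceiling of 84.5%, a turn of 0.861 s and a clock of 16.0 min. My curve puts it at 60.3%, and at 20.0 min the simulated neighbour has reached 65.8%.

All constants stand for no real mixture; what happens was integrated by code.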